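The numbers are invented; the flask was simulated.

Per molar is the unit of the equilibrium constant, so that constant gives a ratio of target to substrate in a flask once it is multiplied by a concentration of reagent, and I had to find out which concentration to take.

in all of them: reagent 1.20 mM; time 25 s

| run | substrate |
|---|---|
| ochre | 0.50 mM |
| teal | 1.0 mM |
| grey | 2.0 mM |

    substrate + reagent ⇌ target (K1 = 710 M⁻¹, k1 = 910 M⁻¹ s⁻¹)
    substrate + target → side product (k2 = 4300 M⁻¹ s⁻¹)

* [target] at the end for ochre, teal, grey, in this order
* how that number moves from the first to the last of them (falls all the way / falls, then rises / hardly changes / rises all the way / rises, then falls)

- percentages count the substrate that a species holds: one side product counts as two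
- "hardly changes" means that all values lie within two and a half points (for a concentration: within two and a half percent of the largest)
- run time (ochre): 25 s

I asked first where the substrate went. At the charge of ochre, substrate consumed target with a half-life of 0.322 s, far shorter than the 25 s of the run, so I took the substrate to end as side product. Each side product costs two substrate but one reagent, so c(reagent) tended to 0.950 mM in ochre, 0.700 mM in teal and 0.200 mM in grey.

I asked next how the remnant divided. Target falls back at 1.28 s⁻¹, and if that outran its loss to substrate, c(target)/c(substrate) stood at a pre-equilibrium equal to the hold, the equilibrium constant times the reagent left: 0.674 in ochre, 0.497 in teal and 0.142 in grey.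

Last I asked how fast the pool W = c(substrate) + c(target) shrank. The second step removes W at 2 k2 c(substrate) c(target), and with the hold h dividing W, the reciprocal of W grew steadily, so that long after the start c(target) = (1 + h)/(2 k2 t). This gave me 0.00779 mM, 0.00696 mM and 0.00531 mM, falling all the way. The assumption stood in grey at the end of the run, where my free substrate of 0.0374 mM made the loss of target 0.161 s⁻¹, less than the 1.28 s⁻¹ of falling back.

The forecast gave 0.0076 mM, 0.0071 mM and 0.0056 mM, a row that falls all the way, in its words “Target falls throughout”.

The simulation gave 0.00760 mM, 0.00698 mM and 0.00531 mM, so the row falls all the way. At the asked time in ochre, the forward first step took substrate 27 times as fast as the second step, and c(target)/c(substrate) stood at 0.671 against a hold of 0.674. In grey at the asked time the same ratio stood at 0.140 against a hold of 0.142, with 18.0% of the reagent charge still free and 97.8% of the substrate charged held in side product.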